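**Plan**

1. Retrosynthetic cuts, in order: the O1–C8a aryl ether bond of the pyranone ring (giving an open hydroquinone β-hydroxy ketone); the side-chain CH2–CH2 bond C2'–C3' (giving a C11 head-group bromide and a C15 (Z)-alkenylborane); the C4–C4a acyl–aryl bond (giving an aryllithium and a δ-lactone); the C12'=C13' alkene (Wittig).
2. Forward: a C5 lactone carrying the future C2 is opened by 2,5-bis(methoxymethoxy)phenyllithium to the aryl ketone; the whole C15 tail is joined by hydroboration/B-alkyl Suzuki–Miyaura coupling; after deprotection the pyranone ring is closed last.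
3. Feature used by the key event: C2'–C3' is an unbranched CH2–CH2 bond. On the head side C2' is primary, has only CH2 neighbours and lies two carbons from C2. On the tail side nine CH2 groups separate it from the only C=C, so a terminal vinyl group on the tail can be told apart from the internal (Z)-alkene by 9-BBN.
4. Feature used by the ring closure: O1 sits on C8a between the acyl-bearing C4a and C8–OH, with C5–OH para to C8–OH. The benzo ring is therefore the adduct of an oxygen nucleophile at C3 of a 2-acyl-1,4-benzoquinone, and no third phenolic oxygen has to be carried or differentiated.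
5. Stereochemistry: C2 (R) comes from the (R)-3-silyloxyglutarate half-ester 1 and its C–O bond is never broken; the (Z)-alkene comes from a salt-free Wittig reaction.

Key step: step 6

Assumption: half-ester 1 is taken as the commercial (R)-enantiomer (a statin side-chain building block); it is otherwise made by desymmetrising alcoholysis of commercial 3-(tert-butyldimethylsilyloxy)glutaric anhydride.

**Route**

Step 1
Reactants: 1 (R)-3-[(tert-butyldimethylsilyl)oxy]-5-methoxy-5-oxopentanoic acid
Product: 3 (R)-4-[(tert-butyldimethylsilyl)oxy]tetrahydro-2H-pyran-2-one, via hydroxy ester 2 (not isolated)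
Conditions: BH3·SMe2, THF, 0 °C → rt; MeOH quench; then PPTS (cat.), PhMe, 60 °C
Reagents that add atoms: none
Why: Borane reduces the free carboxylic acid (through its acyloxyborane) much faster than the methyl ester and spares the silyl ether, and the δ-hydroxy ester then lactonises under mild acid (chemoselective borane reduction, then lactonisation); the stereocentre is untouched, and the choice of which arm is reduced fixes the sense of the lactone.

Step 2
Reactants: 4 hydroquinone
Product: 5 1,4-bis(methoxymethoxy)benzene
Conditions: MOMCl, iPr2NEt, CH2Cl2, 0 °C → rt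
Reagents that add atoms: chloromethyl methyl ether (MOMCl), COCCl
Why: O-alkylation of both phenols (MOM protection) installs the ortho-directing groups needed for step 3, and these groups fall off with acid in step 7.

Step 3
Reactants: 5 1,4-bis(methoxymethoxy)benzene; 3 (R)-4-[(tert-butyldimethylsilyl)oxy]tetrahydro-2H-pyran-2-one
Product: 7 (R)-1-[2,5-bis(methoxymethoxy)phenyl]-3-[(tert-butyldimethylsilyl)oxy]-5-hydroxypentan-1-one, via aryllithium 6 (not isolated)
Conditions: 5, n-BuLi, THF, 0 °C; then added to 3, THF, −78 °C; aq NH4Cl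
Reagents that add atoms: none
Why: Directed ortho-metalation (all four ring C–H are equivalent) should give a single aryllithium, which adds once to the δ-lactone at −78 °C because the lithium lactolate survives until the quench (acylation of an aryllithium by a lactone); this unveils the C4 ketone and the primary C2' alcohol in one operation without touching the stereocentre.

Step 4
Reactants: 7 (R)-1-[2,5-bis(methoxymethoxy)phenyl]-3-[(tert-butyldimethylsilyl)oxy]-5-hydroxypentan-1-one
Product: 8 (S)-1-[2,5-bis(methoxymethoxy)phenyl]-5-bromo-3-[(tert-butyldimethylsilyl)oxy]pentan-1-one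
Conditions: CBr4, PPh3, imidazole, CH2Cl2, 0 °C
Reagents that add atoms: carbon tetrabromide, BrC(Br)(Br)Br
Why: Appel bromination converts the primary alcohol to the primary bromide by SN2 at C5 under buffered conditions that spare MOM, TBS and the β-silyloxy ketone (the descriptor changes from R to S only because the bromoethyl arm gains CIP priority).

Step 5
Reactants: 9 pentyltriphenylphosphonium bromide; 10 dec-9-enal
Product: 12 (Z)-pentadeca-1,10-diene, via phosphorus ylide 11 (not isolated)
Conditions: NaHMDS, THF, 0 °C; then 10, −78 °C → rt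
Reagents that add atoms: none
Why: Wittig olefination of an aliphatic aldehyde with a non-stabilised ylide under salt-free conditions passes through the kinetically favoured cis-oxaphosphetane and should give mainly the (Z)-alkene, while the terminal vinyl group is inert.

Step 6
Reactants: 12 (Z)-pentadeca-1,10-diene; 8 (S)-1-[2,5-bis(methoxymethoxy)phenyl]-5-bromo-3-[(tert-butyldimethylsilyl)oxy]pentan-1-one
Product: 14 (R,Z)-1-[2,5-bis(methoxymethoxy)phenyl]-3-[(tert-butyldimethylsilyl)oxy]icos-15-en-1-one, via alkylborane 13 (not isolated)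
Conditions: 12, 9-BBN-H, THF, 0 °C → rt; then 8, Pd(OAc)2 (4 mol %), PCy3 (8 mol %), K3PO4·H2O, THF, rt
Reagents that add atoms: none
Why: 9-BBN adds anti-Markovnikov to the monosubstituted vinyl group of 12 much faster than to the cis-disubstituted C10=C11 alkene; the alkyl group of borane 13 is then transferred, through its hydroxo/phosphato borate, to the alkylpalladium(II) bromide formed by SN2-type oxidative addition of Pd(0)/PCy3 into the primary C–Br bond of 8, and reductive elimination forms the CH2–CH2 bond. The closest known reaction type is the room-temperature B-alkyl Suzuki–Miyaura coupling of primary alkyl bromides bearing β-hydrogens with B-alkyl-9-BBN reagents under palladium/trialkylphosphine catalysis. No ring is closed and no stereocentre is created; the silyloxy-bearing centre of 8 lies two carbons from the reacting carbon and is not involved. The step needs chemoselective hydroboration (secured by the steric demand of 9-BBN and the terminal position of the vinyl group), retention of the (Z)-geometry with no β-hydride elimination or chain walking (secured by the bulky, electron-rich PCy3, which lets reductive elimination outrun β-hydride elimination), and survival of the enolisable β-silyloxy aryl ketone (secured by the weak, sparingly soluble base at room temperature and by the poor leaving-group ability of the silyloxy group). One operation thereby delivers 15 of the 26 carbons and the only alkene onto a head group that already holds the stereocentre, the ketone and both hydroquinone oxygens, so no reduction is needed after the alkene is in place.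

Step 7
Reactants: 14 (R,Z)-1-[2,5-bis(methoxymethoxy)phenyl]-3-[(tert-butyldimethylsilyl)oxy]icos-15-en-1-one
Product: 15 (R,Z)-1-(2,5-dihydroxyphenyl)-3-hydroxyicos-15-en-1-one
Conditions: HCl (1.25 M in MeOH), THF, 0 °C → rt
Reagents that add atoms: none
Why: Acid-catalysed acetal exchange removes both MOM ethers and methanolysis removes the secondary TBS ether in one pot (global acidic deprotection), at a temperature low enough that the β-hydroxy ketone should not dehydrate; the stereocentre is untouched.

Step 8
Reactants: 15 (R,Z)-1-(2,5-dihydroxyphenyl)-3-hydroxyicos-15-en-1-one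
Product: 18 (R)-2-[(Z)-heptadec-12-en-1-yl]-5,8-dihydroxychroman-4-one, via acylquinone 16 (not isolated), via chromanetrione 17 (not isolated)
Conditions: Ag2O (2.5 equiv), MgSO4, Et2O, rt, dark (CSA cat. if closure lags); filter; then aq Na2S2O4, EtOAc
Reagents that add atoms: none
Why: Proposed new method: Ag2O oxidises the hydroquinone to 2-acyl-1,4-benzoquinone 16, whose C3 is the β-carbon of two enones (ring C1=O and the side-chain C=O); the chain hydroxyl adds there by a 6-endo-trig oxa-Michael addition to give a doubly stabilised enolate that tautomerises to the 5,8-dihydroxychromanone, the excess oxidant (or 16 itself) takes this more electron-rich hydroquinone on to trione 17, and dithionite returns 17 to 18; the carbinol C–O bond is never broken, so C2 keeps its (R) configuration, and only quinone C3 is within reach of a six-membered closure; the closest known reaction type is the conjugate addition of thiols, amines, alcohols and acetate (Thiele–Winter) to C3 of 2-acyl-1,4-benzoquinones followed by enolisation.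

**Compound list**

1 | (R)-3-[(tert-butyldimethylsilyl)oxy]-5-methoxy-5-oxopentanoic acid | OC(=O)C[C@@H](O[Si](C)(C)C(C)(C)C)CC(=O)OC | starting material
2 | methyl (R)-3-[(tert-butyldimethylsilyl)oxy]-5-hydroxypentanoate | OCC[C@@H](O[Si](C)(C)C(C)(C)C)CC(=O)OC | intermediate
3 | (R)-4-[(tert-butyldimethylsilyl)oxy]tetrahydro-2H-pyran-2-one | O=C1C[C@H](O[Si](C)(C)C(C)(C)C)CCO1 | intermediate
4 | hydroquinone | Oc1ccc(O)cc1 | starting material
5 | 1,4-bis(methoxymethoxy)benzene | COCOc1ccc(OCOC)cc1 | intermediate
6 | [2,5-bis(methoxymethoxy)phenyl]lithium | [Li]c1cc(OCOC)ccc1OCOC | intermediate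
7 | (R)-1-[2,5-bis(methoxymethoxy)phenyl]-3-[(tert-butyldimethylsilyl)oxy]-5-hydroxypentan-1-one | OCC[C@@H](O[Si](C)(C)C(C)(C)C)CC(=O)c1cc(OCOC)ccc1OCOC | intermediate
8 | (S)-1-[2,5-bis(methoxymethoxy)phenyl]-5-bromo-3-[(tert-butyldimethylsilyl)oxy]pentan-1-one | BrCC[C@@H](O[Si](C)(C)C(C)(C)C)CC(=O)c1cc(OCOC)ccc1OCOC | intermediate
9 | pentyltriphenylphosphonium bromide | CCCCC[P+](c1ccccc1)(c1ccccc1)c1ccccc1.[Br-] | starting material
10 | dec-9-enal | C=CCCCCCCCC=O | starting material
11 | pentylidene(triphenyl)phosphorane | CCCCC=P(c1ccccc1)(c1ccccc1)c1ccccc1 | intermediate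
12 | (Z)-pentadeca-1,10-diene | C=CCCCCCCC/C=C\CCCC | intermediate
13 | 9-[(Z)-pentadec-10-en-1-yl]-9-borabicyclo[3.3.1]nonane | CCCC/C=C\CCCCCCCCCB1C2CCCC1CCC2 | intermediate
14 | (R,Z)-1-[2,5-bis(methoxymethoxy)phenyl]-3-[(tert-butyldimethylsilyl)oxy]icos-15-en-1-one | CCCC/C=C\CCCCCCCCCCC[C@@H](O[Si](C)(C)C(C)(C)C)CC(=O)c1cc(OCOC)ccc1OCOC | intermediate
15 | (R,Z)-1-(2,5-dihydroxyphenyl)-3-hydroxyicos-15-en-1-one | CCCC/C=C\CCCCCCCCCCC[C@@H](O)CC(=O)c1cc(O)ccc1O | intermediate
16 | 2-[(3R,15Z)-3-hydroxyicos-15-enoyl]cyclohexa-2,5-diene-1,4-dione | CCCC/C=C\CCCCCCCCCCC[C@@H](O)CC(=O)C1=CC(=O)C=CC1=O | intermediate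
17 | (R)-2-[(Z)-heptadec-12-en-1-yl]-2,3-dihydro-4H-chromene-4,5,8-trione | CCCC/C=C\CCCCCCCCCCC[C@@H]1CC(=O)C2=C(O1)C(=O)C=CC2=O | intermediate
18 | (R)-2-[(Z)-heptadec-12-en-1-yl]-5,8-dihydroxychroman-4-one | CCCC/C=C\CCCCCCCCCCC[C@@H]1CC(=O)c2c(O)ccc(O)c2O1 | target

**Step count and risks**

Total steps: 8. Longest linear sequence: 6 (steps 1, 3, 4, 6, 7, 8).

Steps most likely to fail:

Step 8 (proposed new method). The intramolecular addition may be slower than self-condensation of the acylquinone or addition of adventitious water. At the trione stage, deprotonation at C3 followed by β-elimination of the quinone-bound oxygen and re-closure would erode the configuration at C2. The electron-rich product may also be lost by further oxidation before the reductive work-up. The fallback uses known reactions only; it sets out from half-ester 1 and comes back to the route at target 18. It closes the ring by a Mitsunobu etherification, which inverts, so the enantiomeric lactone is used. The ester arm of 1 is reduced instead of the acid arm (LiBH4, THF; then PPTS) to give (S)-4-[(tert-butyldimethylsilyl)oxy]tetrahydro-2H-pyran-2-one F1. Commercial 2,5-dimethoxyphenol is protected (MOMCl, iPr2NEt) as 1,4-dimethoxy-2-(methoxymethoxy)benzene F2, which is lithiated between its two flanking oxygen substituents (n-BuLi, THF, 0 °C) to [3,6-dimethoxy-2-(methoxymethoxy)phenyl]lithium F3. Addition of this aryllithium to F1 at −78 °C gives (S)-3-[(tert-butyldimethylsilyl)oxy]-1-[3,6-dimethoxy-2-(methoxymethoxy)phenyl]-5-hydroxypentan-1-one F4. Appel bromination gives (R)-5-bromo-3-[(tert-butyldimethylsilyl)oxy]-1-[3,6-dimethoxy-2-(methoxymethoxy)phenyl]pentan-1-one F5. Coupling with borane 13 under the conditions of step 6 gives (S,Z)-3-[(tert-butyldimethylsilyl)oxy]-1-[3,6-dimethoxy-2-(methoxymethoxy)phenyl]icos-15-en-1-one F6. Methanolic HCl removes MOM and TBS to give (S,Z)-3-hydroxy-1-(2-hydroxy-3,6-dimethoxyphenyl)icos-15-en-1-one F7. Intramolecular Mitsunobu etherification of the single free phenol (PPh3, DIAD, THF, 0 °C) closes the pyranone with inversion to (R)-2-[(Z)-heptadec-12-en-1-yl]-5,8-dimethoxychroman-4-one F8. BBr3 (CH2Cl2, −78 → 0 °C) then cleaves both methyl ethers to give 18.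

Step 6. β-Hydride elimination from the alkylpalladium intermediate before transmetalation would give reduced and olefinic head-group products, and base-induced loss of silanol from the β-silyloxy aryl ketone would consume the bromide. The fallback moves the fragment union to the ester stage, before the aryl ketone exists; it sets out from hydroxy ester 2 (isolated after the borane reduction of step 1, without the acid treatment) and comes back at 14. Appel bromination of 2 gives methyl (S)-5-bromo-3-[(tert-butyldimethylsilyl)oxy]pentanoate F9. Coupling of F9 with borane 13 (same catalyst system; the ester is far less prone to enolisation and elimination) gives methyl (R,Z)-3-[(tert-butyldimethylsilyl)oxy]icos-15-enoate F10. Aminolysis (MeNHOMe·HCl, i-PrMgCl, THF, −20 °C) gives (R,Z)-3-[(tert-butyldimethylsilyl)oxy]-N-methoxy-N-methylicos-15-enamide F11. Aryllithium 6 then adds once to this Weinreb amide at −78 °C to give 14.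

Step 3. α-Deprotonation of the lactone by the basic aryllithium followed by β-elimination of silanolate, or collapse of the tetrahedral intermediate followed by a second addition, would divert the lactone. The fallback lowers the oxidation level of the electrophile; it sets out from lactone 3 and comes back at 7. DIBAL-H (CH2Cl2, −78 °C) reduces 3 to (4R)-4-[(tert-butyldimethylsilyl)oxy]tetrahydro-2H-pyran-2-ol F12. Aryllithium 6 (2.2 equiv, THF, −78 °C) adds to the open aldehyde form to give (3R)-1-[2,5-bis(methoxymethoxy)phenyl]-3-[(tert-butyldimethylsilyl)oxy]pentane-1,5-diol F13 as a mixture of C1 epimers. MnO2 (CH2Cl2, rt) then oxidises only the benzylic alcohol to give 7.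

**Further compounds**

F1 | step 8 | (S)-4-[(tert-butyldimethylsilyl)oxy]tetrahydro-2H-pyran-2-one | O=C1C[C@@H](O[Si](C)(C)C(C)(C)C)CCO1
F2 | step 8 | 1,4-dimethoxy-2-(methoxymethoxy)benzene | COCOc1cc(OC)ccc1OC
F3 | step 8 | [3,6-dimethoxy-2-(methoxymethoxy)phenyl]lithium | [Li]c1c(OC)ccc(OC)c1OCOC
F4 | step 8 | (S)-3-[(tert-butyldimethylsilyl)oxy]-1-[3,6-dimethoxy-2-(methoxymethoxy)phenyl]-5-hydroxypentan-1-one | OCC[C@H](O[Si](C)(C)C(C)(C)C)CC(=O)c1c(OC)ccc(OC)c1OCOC
F5 | step 8 | (R)-5-bromo-3-[(tert-butyldimethylsilyl)oxy]-1-[3,6-dimethoxy-2-(methoxymethoxy)phenyl]pentan-1-one | BrCC[C@H](O[Si](C)(C)C(C)(C)C)CC(=O)c1c(OC)ccc(OC)c1OCOC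
F6 | step 8 | (S,Z)-3-[(tert-butyldimethylsilyl)oxy]-1-[3,6-dimethoxy-2-(methoxymethoxy)phenyl]icos-15-en-1-one | CCCC/C=C\CCCCCCCCCCC[C@H](O[Si](C)(C)C(C)(C)C)CC(=O)c1c(OC)ccc(OC)c1OCOC
F7 | step 8 | (S,Z)-3-hydroxy-1-(2-hydroxy-3,6-dimethoxyphenyl)icos-15-en-1-one | CCCC/C=C\CCCCCCCCCCC[C@H](O)CC(=O)c1c(OC)ccc(OC)c1O
F8 | step 8 | (R)-2-[(Z)-heptadec-12-en-1-yl]-5,8-dimethoxychroman-4-one | CCCC/C=C\CCCCCCCCCCC[C@@H]1CC(=O)c2c(OC)ccc(OC)c2O1
F9 | step 6 | methyl (S)-5-bromo-3-[(tert-butyldimethylsilyl)oxy]pentanoate | BrCC[C@@H](O[Si](C)(C)C(C)(C)C)CC(=O)OC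
F10 | step 6 | methyl (R,Z)-3-[(tert-butyldimethylsilyl)oxy]icos-15-enoate | CCCC/C=C\CCCCCCCCCCC[C@@H](O[Si](C)(C)C(C)(C)C)CC(=O)OC
F11 | step 6 | (R,Z)-3-[(tert-butyldimethylsilyl)oxy]-N-methoxy-N-methylicos-15-enamide | CCCC/C=C\CCCCCCCCCCC[C@@H](O[Si](C)(C)C(C)(C)C)CC(=O)N(C)OC
F12 | step 3 | (4R)-4-[(tert-butyldimethylsilyl)oxy]tetrahydro-2H-pyran-2-ol | OC1C[C@H](O[Si](C)(C)C(C)(C)C)CCO1
F13 | step 3 | (3R)-1-[2,5-bis(methoxymethoxy)phenyl]-3-[(tert-butyldimethylsilyl)oxy]pentane-1,5-diol | OCC[C@@H](O[Si](C)(C)C(C)(C)C)CC(O)c1cc(OCOC)ccc1OCOC
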